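**Retrosynthetic overview**
1. Target ⇐ 3,4-dimethoxy-2-(12-oxotridecyl)quinoline by selective 4-O-demethylation; the 4-OMe is the masked quinolone C=O and the 3-OMe stays.
2. Key step: the C2–chain bond and the whole keto chain come from one deconstructive Minisci alkylation of 3,4-dimethoxyquinoline with 1-methylcyclododecan-1-ol. β-Scission of the 12-membered ring releases the 12-oxotridecyl radical with its methyl ketone already in place.
3. 3,4-Dimethoxyquinoline ⇐ 3-bromo-4-chloroquinoline (SNAr, then Ullmann methoxylation); 1-methylcyclododecan-1-ol ⇐ cyclododecanone + MeMgBr.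
4. Ring order: no ring is built. The quinoline is bought intact and the only ring event is opening of the cyclododecane. This replaces the usual Camps or Conrad–Limpach ring synthesis with a pre-made C14 keto acid.

Assumption: the target has no stereocentre or stereogenic double bond, so no stereocontrol is needed; PFBI–OH is taken as a catalogue reagent.

**Step 1**
Reactants: 1 cyclododecanone
Product: 2 1-methylcyclododecan-1-ol
Conditions: MeMgBr (1.5 equiv), THF, 0 °C → rt; then H2O
Reagents that add atoms: methylmagnesium bromide, C[Mg]Br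
Why: Grignard 1,2-addition to an unhindered ring ketone gives the tertiary alcohol, and no stereocentre arises because C1 carries two identical ring arms.

**Step 2**
Reactants: 3 3-bromo-4-chloroquinoline
Product: 5 3,4-dimethoxyquinoline, via 3-bromo-4-methoxyquinoline 4 (not isolated)
Conditions: NaOMe (5 equiv), MeOH, 65 °C, 2 h; then CuI (15 mol%), 1,10-phenanthroline (30 mol%), DMF, 110 °C (sealed), 16 h
Reagents that add atoms: sodium methoxide, [Na+].[O-]C
Why: Methoxide first displaces the 4-chloride by SNAr (C4 is a vinylogous imidoyl chloride), and the unactivated 3-bromide is then exchanged by a Cu(I)-catalysed Ullmann-type C–O coupling with the excess methoxide already present.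

**Step 3**
Reactants: 5 3,4-dimethoxyquinoline; 2 1-methylcyclododecan-1-ol; 6 PFBI–OH (4,5,6,7-tetrafluoro-1-hydroxy-1,2-benziodoxol-3(1H)-one)
Product: 8 13-(3,4-dimethoxyquinolin-2-yl)tridecan-2-one, via 4,5,6,7-tetrafluoro-1-[(1-methylcyclododecyl)oxy]-1,2-benziodoxol-3(1H)-one 7 (not isolated)
Conditions: 2 (3 equiv), 6 (2.5 equiv), Ru(bpy)3Cl2 (2 mol%), TFA (2 equiv), HFIP, blue LEDs, 30 °C, Ar
Reagents that add atoms: none
Why: This is a Minisci C–H alkylation driven by alkoxy-radical β-scission: ligand exchange of 2 on the I(III) centre of 6 gives 7, single-electron reduction by photoexcited Ru(II) releases the tertiary alkoxy radical, ring-opening β-scission (primary radical expelled in preference to methyl, methyl ketone formed) gives the 12-oxotridecyl radical, and this adds to the TFA-protonated quinoline at C2, the only free α/γ position, before Ru(III) oxidation and proton loss restore aromaticity.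

**Step 4**
Reactants: 8 13-(3,4-dimethoxyquinolin-2-yl)tridecan-2-one
Product: 9 3-methoxy-2-(12-oxotridecyl)quinolin-4(1H)-one
Conditions: LiCl (5 equiv), TsOH·H2O (2 equiv), DMF, 110 °C
Reagents that add atoms: none
Why: In this acid-assisted SN2 O-demethylation, chloride attacks the methyl of the N-protonated 4-methoxyquinolinium (a vinylogous imidate that leaves as the neutral 4-quinolone), while the 3-OMe is an ordinary aryl ether without that assistance and the ketone is inert.

**Compound list**
1 | cyclododecanone | O=C1CCCCCCCCCCC1 | starting material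
2 | 1-methylcyclododecan-1-ol | CC1(O)CCCCCCCCCCC1 | intermediate
3 | 3-bromo-4-chloroquinoline | Clc1c(Br)cnc2ccccc12 | starting material
4 | 3-bromo-4-methoxyquinoline | COc1c(Br)cnc2ccccc12 | intermediate
5 | 3,4-dimethoxyquinoline | COc1cnc2ccccc2c1OC | intermediate
6 | PFBI–OH, 4,5,6,7-tetrafluoro-1-hydroxy-1,2-benziodoxol-3(1H)-one | OI1OC(=O)c2c(F)c(F)c(F)c(F)c12 | starting material
7 | 4,5,6,7-tetrafluoro-1-[(1-methylcyclododecyl)oxy]-1,2-benziodoxol-3(1H)-one | CC1(CCCCCCCCCCC1)OI2OC(=O)c3c(F)c(F)c(F)c(F)c23 | intermediate
8 | 13-(3,4-dimethoxyquinolin-2-yl)tridecan-2-one | COc1c(OC)c(CCCCCCCCCCCC(C)=O)nc2ccccc12 | intermediate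
9 | 3-methoxy-2-(12-oxotridecyl)quinolin-4(1H)-one | COc1c(CCCCCCCCCCCC(C)=O)[nH]c2ccccc2c1=O | target

**Totals**
Total step count: 4. Longest linear sequence: 3 steps (3 → 5 → 8 → 9; the branch 1 → 2 → 8 → 9 is equally long).

**Three steps most likely to fail**

1. Step 3. The alkoxy radical may undergo transannular 1,5-hydrogen abstraction in the flexible 12-ring instead of β-scission, and the electron-rich dimethoxyquinolinium may trap the radical slowly. The fallback sets out from 1 and returns at 8. It replaces the radical ring opening by a polar retro-Claisen opening and a carboxyl radical precursor. Compound 1 is C-acetylated (LiHMDS, THF, −78 °C, then 1-acetylimidazole) to 2-acetylcyclododecan-1-one F1. Aqueous KOH at reflux adds to the ring carbonyl and cleaves the ring to 13-oxotetradecanoic acid F2. A classical silver-catalysed decarboxylative Minisci alkylation of 5 with F2 (AgNO3 cat., (NH4)2S2O8, TFA, MeCN/H2O, 60 °C) then gives 8.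

2. Step 2. The Ullmann stage may stall on the ortho-alkoxy heteroaryl bromide, or hot methoxide may dealkylate the 4-OMe. The fallback sets out from 4, isolated after the SNAr stage run without copper, and returns at 5. Miyaura borylation (B2pin2, Pd(dppf)Cl2, KOAc, dioxane, 90 °C) gives 4-methoxy-3-(4,4,5,5-tetramethyl-1,3,2-dioxaborolan-2-yl)quinoline F3. Oxidation (H2O2, NaOH, THF, 0 °C) gives 4-methoxyquinolin-3-ol F4. O-Methylation (MeI 1.05 equiv, Cs2CO3, DMF, 0 °C → rt) gives 5.

3. Step 4. The 3-OMe may be partly cleaved as well, giving mixtures. The fallback sets out from 8 and returns at 9. Both ethers are cleaved on purpose (48% HBr, AcOH, 110 °C) to 3-hydroxy-2-(12-oxotridecyl)quinolin-4(1H)-one F5. The acidic 3-OH is then methylated selectively (MeI 1.0 equiv, K2CO3, DMF, rt; the vinylogous-amide N–H is far less nucleophilic) to give 9.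

**Further compounds**
F1 | step 3 | 2-acetylcyclododecan-1-one | CC(=O)C1CCCCCCCCCCC1=O
F2 | step 3 | 13-oxotetradecanoic acid | CC(=O)CCCCCCCCCCCC(=O)O
F3 | step 2 | 4-methoxy-3-(4,4,5,5-tetramethyl-1,3,2-dioxaborolan-2-yl)quinoline | COc1c(B2OC(C)(C)C(C)(C)O2)cnc2ccccc12
F4 | step 2 | 4-methoxyquinolin-3-ol | COc1c(O)cnc2ccccc12
F5 | step 4 | 3-hydroxy-2-(12-oxotridecyl)quinolin-4(1H)-one | CC(=O)CCCCCCCCCCCc1[nH]c2ccccc2c(=O)c1O
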